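The runs come from a simulation from invented constants, noise included.

The closed, stirred vessel holds starting complex, which takes up incoming ligand, frees leaving ligand and becomes complex with one exchanged. That complex repeats the step to give complex with two exchanged, while freed leaving ligand holds further incoming ligand as idle adduct.

| flask | starting complex | incoming ligand | remark | time |
|---|---|---|---|---|
| autumn | 0.0010 M | 1.1 mM | run made earlier |  |
| dawn | 0.0010 M | 1.3 mM | run made earlier |  |
| noon | 0.0010 M | 1.4 mM | run made earlier |  |
| ash | 0.0010 M | 1.00 mM |  | 2.5 min |
| oak | 0.0010 M | 1.50 mM |  | 2.5 min |

| run | time / min | starting complex / % | complex with two exchanged / % |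
|---|---|---|---|
| autumn | 0.200 | 60.4 | 25.6 |
| autumn | 0.667 | 56.4 | 31.4 |
| autumn | 1.33 | 52.9 | 36.6 |
| autumn | 2.00 | 51.2 | 38.5 |
| autumn | 2.50 | 49.1 | 38.4 |
| dawn | 0.500 | 49.9 | 35.5 |
| dawn | 1.00 | 47.1 | 40.3 |
| dawn | 1.50 | 45.9 | 43.7 |
| dawn | 2.00 | 44.3 | 44.4 |
| dawn | 2.50 | 42.4 | 48.3 |
| noon | 0.200 | 53.8 | 33.8 |
| noon | 0.667 | 48.9 | 39.6 |
| noon | 1.33 | 45.7 | 45.2 |
| noon | 2.00 | 42.9 | 48.5 |
| noon | 2.50 | 39.8 | 48.7 |

(scatter of a reading: 1 percentage point)

- for leaving ligand the idle adduct is counted in
- reactions considered so far: starting complex + incoming ligand -> leaving ligand + complex with one exchanged; leaving ligand + incoming ligand <-> idle adduct; complex with one exchanged + incoming ligand -> leaving ligand + complex with two exchanged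

- part of the starting complex that has reacted at the end, ash
- part of the starting complex that has reacted at the end, oak
- what raising the concentration of incoming ligand from its lowest to its highest value here does to the part of the starting complex that has reacted (changes below 5 percentage points count as none) (it rises / it falls / no change)

The readings form a ladder. Fastest is a burst: in the autumn run 39.6% of the starting complex is gone by 0.200 min, and the next 2.30 min take only 11 percentage points more, a crawl far slower than the burst. On the rung beside the burst, complex with one exchanged, taken by difference in autumn, reads 14.0% at the first reading and 12.5% at the last, so it is passed on about as it forms. On the crawl the charge shows: at 2.50 min, autumn has reacted 50.9% and noon 60.2%.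

Those two runs give 0.310: the marginal yield, starting complex reacted at the last reading per extra incoming ligand charged, with 1 point of scatter on each reading. The rest of each extra portion goes to second exchanges and adduct. Stepping down from autumn gives 47.8% for ash, and stepping up from noon gives 63.3% for oak.

The forecast, holding “Conversion at 2.5 min is therefore essentially ligand-limited”, says 47% for ash, a point below this reckoning, 63% for oak, and it rises.

The simulation gives 47.7% for ash and 62.1% for oak: it rises, by 14 points.

    starting complex + incoming ligand → leaving ligand + complex with one exchanged (k = 338 L mol⁻¹ s⁻¹)
    leaving ligand + incoming ligand ⇌ idle adduct, settled at all times (K = 1.30 × 10⁵ L mol⁻¹)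
    complex with one exchanged + incoming ligand → leaving ligand + complex with two exchanged (k = 1710 L mol⁻¹ s⁻¹)

The gap between oak and ash comes from their different charge of incoming ligand: oak given the charge of ash reacts 47.7% rather than 62.1%. Depletion of incoming ligand, the limiting reagent, is a part of why ash stops short: 0.188% of its charge stands free at the end, and without that depletion ash reaches 100% instead of 47.7%. From ash to oak the marginal yield is 0.287. The 0.310 read from autumn and noon, applied to the neighbour flask, like ash but charged with 0.0040 M, promises 0.930 mM more reaction, more than the 0.523 mM of starting complex left in ash. That neighbour flask keeps 0.0087% of its starting complex.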